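**Assumption:** The target SMILES has no stereocentres and no E/Z-defined alkenes, because both olefins end in gem-dimethyl groups. Cudraphenone D (C23H26O5) is therefore achiral, and the "single enantiomer" requirement needs no action.

## Retrosynthetic overview
1. No rings are formed. Both benzene rings are purchased, as 3-hydroxybenzaldehyde and phloroglucinol.
2. The last step is global MOM removal from the tetra-MOM benzophenone.
3. The key disconnection is the aryl–C(=O) bond. It is made by adding a ring-B aryllithium to a ring-A aldehyde and then oxidising the carbinol.
4. The ring-A prenyl group is installed by directed ortho-lithiation at C2, between the masked CHO and the OMOM, followed by prenyl bromide.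
5. The ring-B prenyl group is installed by lithiating tris-MOM phloroglucinol and adding prenyl bromide. A second lithiation then gives the coupling nucleophile.

## Route

**Step 1**
- Reactants: 1, 3-hydroxybenzaldehyde; 2, chloromethyl methyl ether (MOMCl)
- Product: 3, 3-(methoxymethoxy)benzaldehyde
- Conditions: MOMCl (1.3 equiv), i-Pr2NEt, CH2Cl2, 0 °C → rt
- Reagents that add atoms: MOMCl, COCCl
- Why: This is a Williamson-type O-alkylation of the phenol. The MOM group protects the OH and later acts as a strong ortho-directing group.

**Step 2**
- Reactants: 3, 3-(methoxymethoxy)benzaldehyde; 4, prenyl bromide (1-bromo-3-methylbut-2-ene)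
- Product: 5, 3-(methoxymethoxy)-2-(3-methylbut-2-en-1-yl)benzaldehyde
- Conditions: Me2NCH2CH2N(Li)Me (from the amine + n-BuLi, 1.1 equiv), THF, −20 °C. Then n-BuLi (2.5 equiv), −20 → 0 °C. Then prenyl bromide (excess), −78 °C → rt. Work up with cold aq NH4Cl.
- Reagents that add atoms: prenyl bromide, CC(C)=CCBr
- Why: The aldehyde is masked in situ as an α-amino alkoxide (Comins-type directed ortho-metalation). This group and the OMOM both direct lithiation to C2. The aryllithium is alkylated by SN2, and work-up releases the aldehyde.

**Step 3**
- Reactants: 6, phloroglucinol (anhydrous benzene-1,3,5-triol); 2, MOMCl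
- Product: 7, 1,3,5-tris(methoxymethoxy)benzene
- Conditions: NaH (3.6 equiv), MOMCl (3.6 equiv), DMF, 0 °C → rt
- Reagents that add atoms: MOMCl, COCCl (×3)
- Why: This is an exhaustive O-alkylation. The hard oxocarbenium-type electrophile reacts at O rather than C of the phloroglucinolate.

**Step 4**
- Reactants: 7, 1,3,5-tris(methoxymethoxy)benzene; 4, prenyl bromide
- Product: 8, 1,3,5-tris(methoxymethoxy)-2-(3-methylbut-2-en-1-yl)benzene
- Conditions: n-BuLi (1.1 equiv), THF, 0 °C, 1 h. Then prenyl bromide (1.2 equiv), −78 °C → rt.
- Reagents that add atoms: prenyl bromide, CC(C)=CCBr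
- Why: This is a directed ortho-metalation. All three C–H positions are equivalent and each lies between two OMOM groups. SN2 alkylation of the aryllithium gives the linear prenyl arene.

**Step 5**
- Reactants: 8, prenylated tris-MOM arene; 5, ring-A aldehyde
- Product: 9, (±)-[3-(methoxymethoxy)-2-prenylphenyl][2,4,6-tris(methoxymethoxy)-3-prenylphenyl]methanol
- Conditions: 8, n-BuLi (1.1 equiv), THF, 0 °C, 1 h. Then 5 (0.9 equiv), −78 → 0 °C. Quench with aq NH4Cl.
- Reagents that add atoms: none (both partners are listed as reactants)
- Why: A second directed ortho-metalation occurs at either of the two equivalent C–H positions flanked by OMOM groups. The aryllithium then adds 1,2 to the non-enolisable aldehyde. The carbinol centre is racemic and is removed in Step 6. Mass balance: C17H26O6 + C14H18O3 = C31H44O9.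

**Step 6**
- Reactants: 9, diaryl carbinol
- Product: 10, [3-(methoxymethoxy)-2-prenylphenyl][2,4,6-tris(methoxymethoxy)-3-prenylphenyl]methanone
- Conditions: Dess–Martin periodinane (1.5 equiv), NaHCO3, CH2Cl2, 0 °C → rt
- Reagents that add atoms: none
- Why: A buffered Dess–Martin oxidation converts the doubly benzylic alcohol to the ketone. It does not affect the trisubstituted alkenes or the acid-sensitive MOM acetals.

**Step 7**
- Reactants: 10, tetra-MOM benzophenone
- Product: 11, cudraphenone D, (3-hydroxy-2-prenylphenyl)(2,4,6-trihydroxy-3-prenylphenyl)methanone
- Conditions: conc. HCl (approx. 0.3 M final) in MeOH, rt → 40 °C, monitored closely. Quench with aq NaHCO3.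
- Reagents that add atoms: none
- Why: Mild acid acetal solvolysis removes all four MOM groups (loss of 4 × C2H4O gives C23H26O5). It is stopped before the prenyl groups can be protonated and close to chromans. Xanthone formation is not possible because ring A has no ortho OH.

## Compound list
| No. | Name | SMILES | Role |
|---|---|---|---|
| 1 | 3-hydroxybenzaldehyde | O=Cc1cccc(O)c1 | starting material |
| 2 | chloromethyl methyl ether | COCCl | starting material (reagent) |
| 3 | 3-(methoxymethoxy)benzaldehyde | COCOc1cccc(C=O)c1 | intermediate |
| 4 | prenyl bromide | CC(C)=CCBr | starting material (reagent) |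
| 5 | 3-(methoxymethoxy)-2-prenylbenzaldehyde | COCOc1cccc(C=O)c1CC=C(C)C | intermediate |
| 6 | phloroglucinol | Oc1cc(O)cc(O)c1 | starting material |
| 7 | 1,3,5-tris(methoxymethoxy)benzene | COCOc1cc(OCOC)cc(OCOC)c1 | intermediate |
| 8 | 1,3,5-tris(methoxymethoxy)-2-prenylbenzene | COCOc1cc(OCOC)c(CC=C(C)C)c(OCOC)c1 | intermediate |
| 9 | (±)-diaryl carbinol, tetra-MOM | OC(c1cccc(OCOC)c1CC=C(C)C)c1c(OCOC)cc(OCOC)c(CC=C(C)C)c1OCOC | intermediate (racemic; centre removed in Step 6) |
| 10 | tetra-MOM benzophenone | O=C(c1cccc(OCOC)c1CC=C(C)C)c1c(OCOC)cc(OCOC)c(CC=C(C)C)c1OCOC | intermediate |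
| 11 | cudraphenone D | CC(C)=CCc1c(O)cccc1C(=O)c1c(O)cc(O)c(CC=C(C)C)c1O | target (achiral) |

## Summary
- **Total steps:** 7
- **Longest linear sequence:** 5. Either branch counts: Steps 1, 2, 5, 6, 7 or Steps 3, 4, 5, 6, 7.

**Three steps most likely to fail, with fallbacks**

1. **Step 7.** Acid may cyclise an o-prenylphenol to a chroman.
   - Fallback: use allyl bromide instead of prenyl bromide in Steps 2 and 4. Allyl groups resist acid cyclisation.
   - Remove the MOM groups, then convert both allyl groups to prenyl by double cross-metathesis with 2-methyl-2-butene (Grubbs II) on the free tetraphenol. This adds one step.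

2. **Step 2.** One-pot masking, C2-lithiation and prenylation could give incomplete metalation, and the excess BuLi consumes electrophile.
   - Fallback: drop the C–H lithiation. Start from commercial 2-bromo-3-hydroxybenzaldehyde and MOM-protect it.
   - Install the prenyl group by Pd-catalysed Stille coupling with tributyl(3-methylbut-2-enyl)stannane. The step count is unchanged.

3. **Step 5.** Allylic or benzylic deprotonation of 8 may compete with ring lithiation, and the addition is hindered.
   - Fallback: move the ring-B prenylation to the end. Lithiate the unprenylated 7, add it to 5, oxidise, and remove the MOM groups.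
   - Then mono-C-prenylate the acylphloroglucinol ring with prenyl bromide and 1 equiv of aq KOH. Its two free positions are equivalent, and it is far more acidic than the ring-A phenol. The step count is unchanged.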